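**Bench rule.** Feed the reagent slowly. In cedar, side product A stands at 12% by 0.167 h and ends at 17%, though starting material remains at 25%. From cedar to elm the charge rises by a factor of 2.20, and side product A ends at 22%. I read this as a step taking two reagents beside a step taking one, with starting material in both.

| flask | starting material | reagent | remark | time |
|---|---|---|---|---|
| cedar | 0.050 M | 0.70 equiv | run made earlier |  |
| larch | 0.070 M | 0.70 equiv | run made earlier |  |
| elm | 0.11 M | 0.70 equiv | run made earlier |  |
| dawn | 0.050 M | 0.700 equiv (fed, over 6.0 min) | all else is in the flask from the start; the feed brings no volume worth counting | 2.5 h |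
| winter | 0.050 M (fed, over 1.0 h) | 0.700 equiv | all else is in the flask from the start; the feed brings no volume worth counting | 2.5 h |
| dusk | 0.050 M | 0.700 equiv | everything together at the start | 2.5 h |
| autumn | 0.050 M | 0.700 equiv (fed, over 1.0 h) | all else is in the flask from the start; the feed brings no volume worth counting | 2.5 h |

| run | time / h | target / % | side product A / % | starting material / % |
|---|---|---|---|---|
| cedar | 0.167 | 10 | 12 | 75 |
| cedar | 0.500 | 16 | 14 | 55 |
| cedar | 0.833 | 11 | 16 | 44 |
| cedar | 1.33 | 9 | 12 | 36 |
| cedar | 2.00 | 7 | 16 | 26 |
| cedar | 2.50 | 7 | 17 | 25 |
| larch | 0.500 | 7 | 17 | 46 |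
| larch | 1.00 | 10 | 18 | 36 |
| larch | 1.50 | 8 | 20 | 31 |
| larch | 2.00 | 4 | 16 | 27 |
| larch | 2.50 | 2 | 19 | 24 |
| larch | 3.00 | 2 | 18 | 23 |
| elm | 0.500 | 6 | 21 | 45 |
| elm | 1.00 | 3 | 21 | 36 |
| elm | 1.50 | 5 | 21 | 31 |
| elm | 2.00 | 4 | 20 | 29 |
| elm | 2.50 | 3 | 22 | 27 |
| elm | 3.00 | 0 | 22 | 29 |

(readings scatter by 1.5 percentage points)



- which flask leads in share of target in target plus side product A ("all alike" within 1.5 percentage points) (dawn / winter / dusk / autumn / all alike)
- share of target in target plus side product A at the end, dawn
- share of target in target plus side product A at the end, winter
- share of target in target plus side product A at the end, dusk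
- share of target in target plus side product A at the end, autumn

**The crossover.** Side product A then forms against target as reagent concentration over a constant K, a selectivity factor from which starting material cancels. Integrating until the charged reagent R is spent gives A = R/2 − (K/4) ln(1 + 2R/K). Cedar has R = 0.0350 M and A = 0.00850 M. Substituting twice gives 0.0315 M, the crossover concentration, at which both steps run equally fast. This is a reading, with the scatter of the readings. With it, elm should end at 22.3%, and elm reads 22%.

**Feed border.** From its readings I count that cedar has spent about half of its reagent by 0.167 h. That is one early halving and no constant half-life, since my two-reagent step is not first order in reagent and cedar's starting material falls, so I use it as a rough early time scale and no more. Balancing the autumn feed against loss on that scale gives a rough reagent level near 0.00843 M, which is 0.268 of the crossover, against 1.11 at the start of dusk. Dividing the charge at that split, I reckon 12.2% side product A in autumn. The rule's border is feed time over that early scale: 5.99 for autumn, but 0.599 for dawn, whose feed is shorter than that early time. Winter feeds starting material, which cancels, and its reagent starts at the full charge. I reckon no target, so I give no shares.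

**The forecast.** It names autumn, with 28% for dawn, 33% for winter, 27% for dusk and 50% for autumn. It says “Slow reagent feed (autumn) should give A ≈7%, target ≈8%”, so our figures for side product A differ.

**Result.** The autumn flask leads with 48.6%, against 33.0% for dawn, 34.9% for winter and 30.5% for dusk.

    starting material + 2 reagent → side product A (k = 0.300 M⁻² s⁻¹)
    starting material + target → side product B (k = 0.0130 M⁻¹ s⁻¹)
    reagent + target → over-reaction product (k = 9.00 × 10⁻⁴ M⁻¹ s⁻¹)
    starting material + reagent → target (k = 0.00990 M⁻¹ s⁻¹)

**Crossover again.** Autumn ends with 11.5% side product A, its reagent averaging 0.00922 M over the first hour. That mean is 0.293 of the crossover, and the spent reagent, the charge less 11%, divided at that split gives 11.6%. For the dusk recipe with 0.170 equiv reagent, the integrated formula gives 1.70%, and that flask holds 1.64%.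

The earlier runs and the new flask are simulated on assumed constants, noise included.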